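**Plan** (elemanolide numbering: ring C5–C10, lactone O–C6–C7–C11–C12(=O), exocyclic methylene C13)

- Cuts: the C8 ester; C11=C13 back to a C11 methoxycarbonyl group; C6–C7 and C11–C12 together; C5–C10 (ester enolate Claisen); C8–C9 (vinylogous aldol).
- Enabling feature: the lactone ring O–C6–C7–C11–C12 is a formal (3+2) adduct of a C6–O–C12 unit across C7=C11, and C6–C7 is also the last bond of the cyclohexane C5–C10. An open chain with C6 as an α-iodoalkyl phenyl carbonate (radical donor at C6, acyl acceptor at C12) and C7=C11 as an enoate can therefore close both rings in one reductive event.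
- Forward order: aldol (C8–C9), cross-metathesis (enoate), esterification and Ireland–Claisen (C5–C10), aldehyde, iodo carbonate, SmI2 annulation (cyclohexane, then lactone), decarboxylative methylenation, C8 acylation, deprotection.
- Stereochemistry: C8 from the catalytic asymmetric vinylogous aldol; C5/C10 from the chiral boron-enolate Claisen ((E)-alkene, E(O)-enolate, chair); C6/C7 from the chair transition state of the radical closure under control of C5, C8 and C10; the side-chain carbinol from (R)-butane-1,2,4-triol acetonide.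
- Helpers: iodide and phenoxide leave in the key step; the C11 ester is lost as CO2 when C13 is installed; the two silyl ethers and the acetonide come off at the end.

Key step: step 13

Assumption: the enantiomers of the aldol catalyst (step 2) and of the boron controller (step 10) are named by analogy with their usual sense of induction; if the sense were opposite, the antipodal reagent would be used with nothing else changed.

Step 1
Reactants: 1 methyl 3-methylbut-2-enoate
Product: 2 tert-butyl[(1-methoxy-3-methylbuta-1,3-dien-1-yl)oxy]dimethylsilane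
Conditions: LiN(i-Pr)2, THF, −78 °C; then t-BuMe2SiCl, DMPU, −78 °C → rt
Reagents that add atoms: tert-butyldimethylsilyl chloride, CC(C)(C)[Si](C)(C)Cl
Why: Kinetic γ-deprotonation of the unsaturated ester and O-silylation of the extended enolate (silyl ketene acetal formation) should give the silyl dienol ether needed for the vinylogous aldol.

Step 2
Reactants: 2 tert-butyl[(1-methoxy-3-methylbuta-1,3-dien-1-yl)oxy]dimethylsilane; 3 (E)-but-2-enal
Product: 4 methyl (2E,5S,6E)-5-hydroxy-3-methylocta-2,6-dienoate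
Conditions: SiCl4 (1.1 equiv), (S,S)-binaphthyl-2,2'-diamine-derived bisphosphoramide Lewis base (pentane-1,5-diyl linked, 2 mol %), i-Pr2NEt (10 mol %), CH2Cl2, −78 °C; aq. NaHCO3
Reagents that add atoms: none
Why: Lewis base-activated SiCl4 vinylogous Mukaiyama aldol addition, in which the dienolate reacts at its γ-carbon with the aldehyde held in the chiral phosphoramide-bound silyl cation, should set C8 (S) by catalyst control and give the (E)-trisubstituted enoate.

Step 3
Reactants: 4 methyl (2E,5S,6E)-5-hydroxy-3-methylocta-2,6-dienoate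
Product: 5 methyl (2E,5S,6E)-3-methyl-5-(triethylsilyloxy)octa-2,6-dienoate
Conditions: Et3SiCl, imidazole, CH2Cl2, 0 °C
Reagents that add atoms: triethylsilyl chloride, CC[Si](Cl)(CC)CC
Why: Standard silylation of the secondary allylic alcohol; triethylsilyl is chosen because it can later be removed beside a primary tert-butyldimethylsilyl ether.

Step 4
Reactants: 5 methyl (2E,5S,6E)-3-methyl-5-(triethylsilyloxy)octa-2,6-dienoate
Product: 6 (2E,5S,6E)-3-methyl-5-(triethylsilyloxy)octa-2,6-dien-1-ol
Conditions: i-Bu2AlH (2.2 equiv), CH2Cl2, −78 °C; aq. potassium sodium tartrate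
Reagents that add atoms: none
Why: 1,2-Reduction of the α,β-unsaturated ester by diisobutylaluminium hydride at low temperature should give the (E)-allylic alcohol without touching the silyl ether or the alkenes.

Step 5
Reactants: 6 (2E,5S,6E)-3-methyl-5-(triethylsilyloxy)octa-2,6-dien-1-ol; 7 methyl acrylate
Product: 8 methyl (2E,4S,6E)-8-hydroxy-6-methyl-4-(triethylsilyloxy)octa-2,6-dienoate
Conditions: second-generation Hoveyda–Grubbs catalyst (5 mol %), methyl acrylate (5 equiv), CH2Cl2, 40 °C
Reagents that add atoms: none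
Why: Olefin cross-metathesis of the 1-propenyl group with excess acrylate (propene lost) should install the (E)-enoate acceptor; the trisubstituted alkene is inert and no ring-closing partner exists at this stage.

Step 6
Reactants: 9 4-methoxy-2-methylidene-4-oxobutanoic acid (itaconic acid 4-methyl ester)
Product: 10 methyl 3-(hydroxymethyl)but-3-enoate
Conditions: BH3·SMe2 (1.1 equiv), THF, −10 °C → rt; then H2O; used directly
Reagents that add atoms: none
Why: Borane reduces the free carboxylic acid much faster than the ester or the electron-poor 1,1-disubstituted alkene (chemoselective acid reduction).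

Step 7
Reactants: 10 methyl 3-(hydroxymethyl)but-3-enoate
Product: 11 methyl 3-[(tert-butyldimethylsilyloxy)methyl]but-3-enoate
Conditions: t-BuMe2SiCl, imidazole, CH2Cl2, 0 °C → rt
Reagents that add atoms: tert-butyldimethylsilyl chloride, CC(C)(C)[Si](C)(C)Cl
Why: Silylation of the primary allylic alcohol prevents lactonization and masks the future C15 hydroxyl through the route.

Step 8
Reactants: 11 methyl 3-[(tert-butyldimethylsilyloxy)methyl]but-3-enoate
Product: 12 3-[(tert-butyldimethylsilyloxy)methyl]but-3-enoic acid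
Conditions: LiOH, THF–H2O (3:1), 0 °C; then 1 M HCl to pH 4
Reagents that add atoms: lithium hydroxide, [Li+].[OH-]
Why: Cold saponification of the unhindered methyl ester should give the β,γ-unsaturated acid before the double bond can move into conjugation.

Step 9
Reactants: 8 methyl (2E,4S,6E)-8-hydroxy-6-methyl-4-(triethylsilyloxy)octa-2,6-dienoate; 12 3-[(tert-butyldimethylsilyloxy)methyl]but-3-enoic acid
Product: 13 methyl (2E,4S,6E)-8-({3-[(tert-butyldimethylsilyloxy)methyl]but-3-enoyl}oxy)-6-methyl-4-(triethylsilyloxy)octa-2,6-dienoate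
Conditions: DCC, DMAP (5 mol %), CH2Cl2, −10 °C → rt
Reagents that add atoms: none
Why: Carbodiimide (Steglich) esterification of the primary allylic alcohol under nearly neutral conditions should give the allyl ester needed for the Claisen rearrangement.

Step 10
Reactants: 13 methyl (2E,4S,6E)-8-({3-[(tert-butyldimethylsilyloxy)methyl]but-3-enoyl}oxy)-6-methyl-4-(triethylsilyloxy)octa-2,6-dienoate
Product: 14 (2R,3S,5S,6E)-2-[3-(tert-butyldimethylsilyloxy)prop-1-en-2-yl]-3-ethenyl-8-methoxy-3-methyl-8-oxo-5-(triethylsilyloxy)oct-6-enoic acid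
Conditions: (R,R)-2-bromo-4,5-diphenyl-1,3-bis[3,5-bis(trifluoromethyl)phenylsulfonyl]-1,3,2-diazaborolidine (2.2 equiv), Et3N, toluene–hexane, −78 °C; then 4 °C, 3 d; aq. work-up
Reagents that add atoms: none
Why: Enantioselective Ireland–Claisen rearrangement through a chiral boron ketene acetal: soft enolization should give the E(O)-enolate, whose chair [3,3] transition state with the (E)-trisubstituted allyl unit (C9 equatorial, methyl axial) gives the required relative configuration of C5 and quaternary C10, while the C2-symmetric diazaborolidine selects the enolate face and so the absolute configuration.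

Step 11
Reactants: 14 (2R,3S,5S,6E)-2-[3-(tert-butyldimethylsilyloxy)prop-1-en-2-yl]-3-ethenyl-8-methoxy-3-methyl-8-oxo-5-(triethylsilyloxy)oct-6-enoic acid
Product: 16 methyl (2E,4S,6S,7R)-7-[3-(tert-butyldimethylsilyloxy)prop-1-en-2-yl]-6-ethenyl-6-methyl-8-oxo-4-(triethylsilyloxy)oct-2-enoate, via acid chloride 15 (not isolated)
Conditions: 1-chloro-N,N,2-trimethylprop-1-en-1-amine, CH2Cl2, 0 °C; then LiAlH(Ot-Bu)3, THF, −78 °C
Reagents that add atoms: none
Why: Neutral acid chloride formation and Rosenmund-type hydride reduction with the hindered LiAlH(Ot-Bu)3 should stop at the aldehyde and spare the enoate; no base is present, so C5 is not epimerized.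

Step 12
Reactants: 16 methyl (2E,4S,6S,7R)-7-[3-(tert-butyldimethylsilyloxy)prop-1-en-2-yl]-6-ethenyl-6-methyl-8-oxo-4-(triethylsilyloxy)oct-2-enoate
Product: 17 methyl (2E,4S,6S,7R,8RS)-7-[3-(tert-butyldimethylsilyloxy)prop-1-en-2-yl]-6-ethenyl-8-iodo-6-methyl-8-(phenoxycarbonyloxy)-4-(triethylsilyloxy)oct-2-enoate
Conditions: PhOCOCl (1.5 equiv), NaI (2 equiv), ZnI2 (5 mol %), MeCN–CH2Cl2, 0 °C, dark; filter, concentrate, use at once
Reagents that add atoms: phenyl chloroformate, O=C(Cl)Oc1ccccc1; sodium iodide, [Na+].[I-]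
Why: Addition of an acyl halide across the aldehyde C=O (α-haloalkyl ester formation, here with the iodoformate formed in the flask) should place the radical precursor on C6 and the acyl acceptor C12 on the same oxygen; the new centre forms as a mixture that converges in step 13.

Step 13
Reactants: 17 methyl (2E,4S,6S,7R,8RS)-7-[3-(tert-butyldimethylsilyloxy)prop-1-en-2-yl]-6-ethenyl-8-iodo-6-methyl-8-(phenoxycarbonyloxy)-4-(triethylsilyloxy)oct-2-enoate
Product: 18 methyl (3RS,3aS,4S,6S,7R,7aR)-7-[3-(tert-butyldimethylsilyloxy)prop-1-en-2-yl]-6-ethenyl-6-methyl-2-oxo-4-(triethylsilyloxy)octahydro-1-benzofuran-3-carboxylate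
Conditions: SmI2 (2.5 equiv, 0.1 M in THF, added over 1 h), THF, −78 °C → rt; aq. NH4Cl
Reagents that add atoms: none
Why: Proposed new method: SmI2 should reduce the weak C–I bond next to the carbonate oxygen to the planar α-(phenoxycarbonyloxy)alkyl radical at C6 (both epimers of 17 converge), which adds 6-exo-trig to the enoate β-carbon C7; the α-ester radical at C11 is reduced by a second SmI2 to the trivalent samarium enolate, which attacks the carbonate carbon C12 in a 5-exo-trig Claisen-type acyl substitution and expels phenoxide, so the cyclohexane (C6–C7) and the γ-lactone (C11–C12) close in one operation. The closest known reactions are SmI2-mediated sequential radical cyclization/intramolecular nucleophilic acyl substitution and SmI2 couplings of α-oxygenated (anomeric) radicals with acrylates; the untested element is an α-iodoalkyl carbonate serving as a three-atom C–O–C(=O) partner for an alkene. C6 and C7 are set in a chair transition state with the C5 side chain, the C8 silyloxy group and the C10 vinyl group equatorial: the carbonate oxygen on C6 must be equatorial to avoid the axial C10 methyl, and the enoate on C7 is equatorial to avoid allylic strain with the C8 substituent, which gives the trans arrangement at C6/C7 and hence the trans ring fusion. C11 forms as an epimeric mixture that is removed in step 14. The step needs cyclization to outrun reduction of the C6 radical (slow addition of SmI2, no HMPA, activated enoate, Thorpe–Ingold help from quaternary C10) and needs loss of phenoxide and not of the ring alkoxide from the tetrahedral intermediate (phenoxide is the better leaving group).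

Step 14
Reactants: 18 methyl (3RS,3aS,4S,6S,7R,7aR)-7-[3-(tert-butyldimethylsilyloxy)prop-1-en-2-yl]-6-ethenyl-6-methyl-2-oxo-4-(triethylsilyloxy)octahydro-1-benzofuran-3-carboxylate
Product: 20 (3aS,4S,6S,7R,7aR)-7-[3-(tert-butyldimethylsilyloxy)prop-1-en-2-yl]-6-ethenyl-6-methyl-3-methylidene-4-(triethylsilyloxy)hexahydro-1-benzofuran-2(3H)-one, via α-carboxy lactone 19 (not isolated)
Conditions: LiOH, THF–H2O, 0 °C → rt; 1 M HCl to pH 3; then Et2NH, 37 % aq. CH2O, 60 °C
Reagents that add atoms: formaldehyde, C=O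
Why: Saponification of the malonate-type ester, then Mannich reaction of the lactone acid with formaldehyde/diethylamine and decarboxylative elimination (classical α-methylenation of α-carboxy lactones), should install C13 and remove the activating group together with the C11 stereocentre.

Step 15
Reactants: 20 (3aS,4S,6S,7R,7aR)-7-[3-(tert-butyldimethylsilyloxy)prop-1-en-2-yl]-6-ethenyl-6-methyl-3-methylidene-4-(triethylsilyloxy)hexahydro-1-benzofuran-2(3H)-one
Product: 21 (3aR,4S,6S,7R,7aR)-7-[3-(tert-butyldimethylsilyloxy)prop-1-en-2-yl]-6-ethenyl-4-hydroxy-6-methyl-3-methylidenehexahydro-1-benzofuran-2(3H)-one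
Conditions: pyridinium p-toluenesulfonate (0.2 equiv), MeOH–CH2Cl2 (1:1), 0 °C
Reagents that add atoms: none
Why: Mild acid-catalysed methanolysis should cleave the secondary triethylsilyl ether selectively beside the primary tert-butyldimethylsilyl ether.

Step 16
Reactants: 22 2-[(4R)-2,2-dimethyl-1,3-dioxolan-4-yl]ethan-1-ol
Product: 23 2-[(4R)-2,2-dimethyl-1,3-dioxolan-4-yl]acetaldehyde
Conditions: Dess–Martin periodinane, NaHCO3, CH2Cl2, 0 °C → rt
Reagents that add atoms: none
Why: Buffered Dess–Martin oxidation of the primary alcohol; the stereocentre is β to the new carbonyl and is not affected.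

Step 17
Reactants: 23 2-[(4R)-2,2-dimethyl-1,3-dioxolan-4-yl]acetaldehyde
Product: 24 2-[(4R)-2,2-dimethyl-1,3-dioxolan-4-yl]prop-2-enal
Conditions: CH2=NMe2+ I− (Eschenmoser's salt), Et3N, CH2Cl2, rt
Reagents that add atoms: Eschenmoser's salt (N,N-dimethylmethaniminium iodide), C=[N+](C)C.[I-]
Why: Mannich reaction with the iminium salt followed by amine elimination (α-methylenation of aldehydes) should give the 2-substituted acrolein without involving the β-alkoxy stereocentre.

Step 18
Reactants: 24 2-[(4R)-2,2-dimethyl-1,3-dioxolan-4-yl]prop-2-enal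
Product: 25 2-[(4R)-2,2-dimethyl-1,3-dioxolan-4-yl]prop-2-enoic acid
Conditions: NaClO2, NaH2PO4, 2-methylbut-2-ene, t-BuOH–H2O, 0 °C → rt
Reagents that add atoms: sodium chlorite, [Na+].[O-]Cl=O
Why: Pinnick oxidation converts the enal into the acrylic acid without touching the alkene or the acetonide.

Step 19
Reactants: 21 (3aR,4S,6S,7R,7aR)-7-[3-(tert-butyldimethylsilyloxy)prop-1-en-2-yl]-6-ethenyl-4-hydroxy-6-methyl-3-methylidenehexahydro-1-benzofuran-2(3H)-one; 25 2-[(4R)-2,2-dimethyl-1,3-dioxolan-4-yl]prop-2-enoic acid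
Product: 27 (3aR,4S,6S,7R,7aR)-7-[3-(tert-butyldimethylsilyloxy)prop-1-en-2-yl]-6-ethenyl-6-methyl-3-methylidene-2-oxooctahydro-1-benzofuran-4-yl 2-[(4R)-2,2-dimethyl-1,3-dioxolan-4-yl]prop-2-enoate, via mixed anhydride 26 (not isolated)
Conditions: 2,4,6-trichlorobenzoyl chloride, Et3N, toluene, rt; then 21, DMAP (0.3 equiv), toluene, rt
Reagents that add atoms: none
Why: Yamaguchi esterification, in which 4-(dimethylamino)pyridine opens the mixed anhydride at the less hindered acrylic carbonyl and the acylpyridinium acylates the equatorial C8 hydroxyl, should join the fragments without touching any stereocentre.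

Step 20
Reactants: 27 (3aR,4S,6S,7R,7aR)-7-[3-(tert-butyldimethylsilyloxy)prop-1-en-2-yl]-6-ethenyl-6-methyl-3-methylidene-2-oxooctahydro-1-benzofuran-4-yl 2-[(4R)-2,2-dimethyl-1,3-dioxolan-4-yl]prop-2-enoate
Product: 28 (3aR,4S,6S,7R,7aR)-6-ethenyl-7-(3-hydroxyprop-1-en-2-yl)-6-methyl-3-methylidene-2-oxooctahydro-1-benzofuran-4-yl (3R)-3,4-dihydroxy-2-methylidenebutanoate (target)
Conditions: AcOH–H2O (4:1), 35 °C
Reagents that add atoms: none
Why: Aqueous acetic acid should hydrolyse the terminal acetonide and the primary silyl ether in one operation, mildly enough for the two α-methylene carbonyl groups and the allylic alcohol.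

**Compound list**

1 | methyl 3-methylbut-2-enoate | COC(=O)C=C(C)C | starting material
2 | tert-butyl[(1-methoxy-3-methylbuta-1,3-dien-1-yl)oxy]dimethylsilane | COC(O[Si](C)(C)C(C)(C)C)=CC(C)=C | intermediate
3 | (E)-but-2-enal | C/C=C/C=O | starting material
4 | methyl (2E,5S,6E)-5-hydroxy-3-methylocta-2,6-dienoate | COC(=O)/C=C(\C)C[C@H](O)/C=C/C | intermediate
5 | methyl (2E,5S,6E)-3-methyl-5-(triethylsilyloxy)octa-2,6-dienoate | COC(=O)/C=C(\C)C[C@H](O[Si](CC)(CC)CC)/C=C/C | intermediate
6 | (2E,5S,6E)-3-methyl-5-(triethylsilyloxy)octa-2,6-dien-1-ol | OC/C=C(\C)C[C@H](O[Si](CC)(CC)CC)/C=C/C | intermediate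
7 | methyl acrylate | C=CC(=O)OC | starting material
8 | methyl (2E,4S,6E)-8-hydroxy-6-methyl-4-(triethylsilyloxy)octa-2,6-dienoate | OC/C=C(\C)C[C@H](O[Si](CC)(CC)CC)/C=C/C(=O)OC | intermediate
9 | 4-methoxy-2-methylidene-4-oxobutanoic acid | C=C(CC(=O)OC)C(=O)O | starting material
10 | methyl 3-(hydroxymethyl)but-3-enoate | C=C(CO)CC(=O)OC | intermediate
11 | methyl 3-[(tert-butyldimethylsilyloxy)methyl]but-3-enoate | C=C(CO[Si](C)(C)C(C)(C)C)CC(=O)OC | intermediate
12 | 3-[(tert-butyldimethylsilyloxy)methyl]but-3-enoic acid | C=C(CO[Si](C)(C)C(C)(C)C)CC(=O)O | intermediate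
13 | methyl (2E,4S,6E)-8-({3-[(tert-butyldimethylsilyloxy)methyl]but-3-enoyl}oxy)-6-methyl-4-(triethylsilyloxy)octa-2,6-dienoate | C=C(CO[Si](C)(C)C(C)(C)C)CC(=O)OC/C=C(\C)C[C@H](O[Si](CC)(CC)CC)/C=C/C(=O)OC | intermediate
14 | (2R,3S,5S,6E)-2-[3-(tert-butyldimethylsilyloxy)prop-1-en-2-yl]-3-ethenyl-8-methoxy-3-methyl-8-oxo-5-(triethylsilyloxy)oct-6-enoic acid | C=C[C@](C)(C[C@H](O[Si](CC)(CC)CC)/C=C/C(=O)OC)[C@@H](C(=O)O)C(=C)CO[Si](C)(C)C(C)(C)C | intermediate
15 | methyl (2E,4S,6S,7R)-7-[3-(tert-butyldimethylsilyloxy)prop-1-en-2-yl]-8-chloro-6-ethenyl-6-methyl-8-oxo-4-(triethylsilyloxy)oct-2-enoate (acid chloride of 14) | C=C[C@](C)(C[C@H](O[Si](CC)(CC)CC)/C=C/C(=O)OC)[C@@H](C(=O)Cl)C(=C)CO[Si](C)(C)C(C)(C)C | intermediate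
16 | methyl (2E,4S,6S,7R)-7-[3-(tert-butyldimethylsilyloxy)prop-1-en-2-yl]-6-ethenyl-6-methyl-8-oxo-4-(triethylsilyloxy)oct-2-enoate | C=C[C@](C)(C[C@H](O[Si](CC)(CC)CC)/C=C/C(=O)OC)[C@@H](C=O)C(=C)CO[Si](C)(C)C(C)(C)C | intermediate
17 | methyl (2E,4S,6S,7R,8RS)-7-[3-(tert-butyldimethylsilyloxy)prop-1-en-2-yl]-6-ethenyl-8-iodo-6-methyl-8-(phenoxycarbonyloxy)-4-(triethylsilyloxy)oct-2-enoate | C=C[C@](C)(C[C@H](O[Si](CC)(CC)CC)/C=C/C(=O)OC)[C@@H](C(I)OC(=O)Oc1ccccc1)C(=C)CO[Si](C)(C)C(C)(C)C | intermediate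
18 | methyl (3RS,3aS,4S,6S,7R,7aR)-7-[3-(tert-butyldimethylsilyloxy)prop-1-en-2-yl]-6-ethenyl-6-methyl-2-oxo-4-(triethylsilyloxy)octahydro-1-benzofuran-3-carboxylate | C=C[C@]1(C)C[C@H](O[Si](CC)(CC)CC)[C@H]2C(C(=O)OC)C(=O)O[C@@H]2[C@H]1C(=C)CO[Si](C)(C)C(C)(C)C | intermediate
19 | (3RS,3aS,4S,6S,7R,7aR)-7-[3-(tert-butyldimethylsilyloxy)prop-1-en-2-yl]-6-ethenyl-6-methyl-2-oxo-4-(triethylsilyloxy)octahydro-1-benzofuran-3-carboxylic acid | C=C[C@]1(C)C[C@H](O[Si](CC)(CC)CC)[C@H]2C(C(=O)O)C(=O)O[C@@H]2[C@H]1C(=C)CO[Si](C)(C)C(C)(C)C | intermediate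
20 | (3aS,4S,6S,7R,7aR)-7-[3-(tert-butyldimethylsilyloxy)prop-1-en-2-yl]-6-ethenyl-6-methyl-3-methylidene-4-(triethylsilyloxy)hexahydro-1-benzofuran-2(3H)-one | C=C[C@]1(C)C[C@H](O[Si](CC)(CC)CC)[C@H]2C(=C)C(=O)O[C@@H]2[C@H]1C(=C)CO[Si](C)(C)C(C)(C)C | intermediate
21 | (3aR,4S,6S,7R,7aR)-7-[3-(tert-butyldimethylsilyloxy)prop-1-en-2-yl]-6-ethenyl-4-hydroxy-6-methyl-3-methylidenehexahydro-1-benzofuran-2(3H)-one | C=C[C@]1(C)C[C@H](O)[C@H]2C(=C)C(=O)O[C@@H]2[C@H]1C(=C)CO[Si](C)(C)C(C)(C)C | intermediate
22 | 2-[(4R)-2,2-dimethyl-1,3-dioxolan-4-yl]ethan-1-ol | OCC[C@@H]1COC(C)(C)O1 | starting material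
23 | 2-[(4R)-2,2-dimethyl-1,3-dioxolan-4-yl]acetaldehyde | O=CC[C@@H]1COC(C)(C)O1 | intermediate
24 | 2-[(4R)-2,2-dimethyl-1,3-dioxolan-4-yl]prop-2-enal | C=C(C=O)[C@@H]1COC(C)(C)O1 | intermediate
25 | 2-[(4R)-2,2-dimethyl-1,3-dioxolan-4-yl]prop-2-enoic acid | C=C(C(=O)O)[C@@H]1COC(C)(C)O1 | intermediate
26 | 2-[(4R)-2,2-dimethyl-1,3-dioxolan-4-yl]prop-2-enoic 2,4,6-trichlorobenzoic anhydride | C=C(C(=O)OC(=O)c1c(Cl)cc(Cl)cc1Cl)[C@@H]1COC(C)(C)O1 | intermediate
27 | (3aR,4S,6S,7R,7aR)-7-[3-(tert-butyldimethylsilyloxy)prop-1-en-2-yl]-6-ethenyl-6-methyl-3-methylidene-2-oxooctahydro-1-benzofuran-4-yl 2-[(4R)-2,2-dimethyl-1,3-dioxolan-4-yl]prop-2-enoate | C=C[C@]1(C)C[C@H](OC(=O)C(=C)[C@@H]3COC(C)(C)O3)[C@H]2C(=C)C(=O)O[C@@H]2[C@H]1C(=C)CO[Si](C)(C)C(C)(C)C | intermediate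
28 | (3aR,4S,6S,7R,7aR)-6-ethenyl-7-(3-hydroxyprop-1-en-2-yl)-6-methyl-3-methylidene-2-oxooctahydro-1-benzofuran-4-yl (3R)-3,4-dihydroxy-2-methylidenebutanoate | C=C[C@]1(C)C[C@H](OC(=O)C(=C)[C@@H](O)CO)[C@H]2C(=C)C(=O)O[C@@H]2[C@H]1C(=C)CO | target

**Totals.** 20 steps in all; longest linear sequence 14 steps (steps 1–5, 9–15, 19, 20).

**Steps most likely to fail**

Step 13 (key step). The C6 radical may be reduced to the carbanion or transfer hydrogen (for example from C8) before it cyclizes, or the samarium enolate may be protonated instead of acylating. The fallback uses known chemistry and sets out from aldehyde 16. SmI2 with t-BuOH in THF at −78 °C should effect ketyl–olefin 6-exo cyclization onto the enoate and give the trans hydroxy ester methyl 2-[(1S,2R,3R,4S,6S)-3-[3-(tert-butyldimethylsilyloxy)prop-1-en-2-yl]-4-ethenyl-2-hydroxy-4-methyl-6-(triethylsilyloxy)cyclohexyl]acetate F1. Catalytic p-toluenesulfonic acid should lactonize it to the trans-fused lactone (3aS,4S,6S,7R,7aR)-7-[3-(tert-butyldimethylsilyloxy)prop-1-en-2-yl]-6-ethenyl-6-methyl-4-(triethylsilyloxy)hexahydro-1-benzofuran-2(3H)-one F2; here the former enoate carbon becomes the lactone carbonyl. Formylation (NaH, HCO2Et) should give the 3-(hydroxymethylidene) lactone F3, and paraformaldehyde in THF (aldol, formyl transfer, elimination of formate) should convert it into the α-methylene lactone 20, where the route is rejoined.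

Step 10. The boron enolate may form with poor geometry or poor face control, or the bromoborane may be diverted by the Lewis-basic enoate and silyl ethers. The fallback sets out from ester 13: a classical Ireland–Claisen rearrangement (KN(SiMe3)2, Me3SiCl, THF, −78 °C → rt, E(O)-silyl ketene acetal) should give, after hydrolytic work-up, acid 14 together with (2S,3R,5S,6E)-2-[3-(tert-butyldimethylsilyloxy)prop-1-en-2-yl]-3-ethenyl-8-methoxy-3-methyl-8-oxo-5-(triethylsilyloxy)oct-6-enoic acid F4. The two are diastereomers because of C8 and would be separated by chromatography; the route is rejoined at 14.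

Step 12. The α-iodoalkyl carbonate may decompose as it forms (loss of HI, reversion to the aldehyde, epimerization at C5). The fallback sets out from aldehyde 16: chloride-catalysed addition of phenyl chloroformate (catalytic pyridine, CH2Cl2) should give the more stable, purifiable methyl (2E,4S,6S,7R,8RS)-7-[3-(tert-butyldimethylsilyloxy)prop-1-en-2-yl]-8-chloro-6-ethenyl-6-methyl-8-(phenoxycarbonyloxy)-4-(triethylsilyloxy)oct-2-enoate F5. Finkelstein exchange (NaI, acetone) just before the key step converts it into 17, where the route is rejoined.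

**Further compounds**

F1 | step 13 | methyl 2-[(1S,2R,3R,4S,6S)-3-[3-(tert-butyldimethylsilyloxy)prop-1-en-2-yl]-4-ethenyl-2-hydroxy-4-methyl-6-(triethylsilyloxy)cyclohexyl]acetate | C=C[C@]1(C)C[C@H](O[Si](CC)(CC)CC)[C@@H](CC(=O)OC)[C@H](O)[C@H]1C(=C)CO[Si](C)(C)C(C)(C)C
F2 | step 13 | (3aS,4S,6S,7R,7aR)-7-[3-(tert-butyldimethylsilyloxy)prop-1-en-2-yl]-6-ethenyl-6-methyl-4-(triethylsilyloxy)hexahydro-1-benzofuran-2(3H)-one | C=C[C@]1(C)C[C@H](O[Si](CC)(CC)CC)[C@H]2CC(=O)O[C@@H]2[C@H]1C(=C)CO[Si](C)(C)C(C)(C)C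
F3 | step 13 | (3aS,4S,6S,7R,7aR)-7-[3-(tert-butyldimethylsilyloxy)prop-1-en-2-yl]-6-ethenyl-3-(hydroxymethylidene)-6-methyl-4-(triethylsilyloxy)hexahydro-1-benzofuran-2(3H)-one | C=C[C@]1(C)C[C@H](O[Si](CC)(CC)CC)[C@H]2C(=CO)C(=O)O[C@@H]2[C@H]1C(=C)CO[Si](C)(C)C(C)(C)C
F4 | step 10 | (2S,3R,5S,6E)-2-[3-(tert-butyldimethylsilyloxy)prop-1-en-2-yl]-3-ethenyl-8-methoxy-3-methyl-8-oxo-5-(triethylsilyloxy)oct-6-enoic acid | C=C[C@@](C)(C[C@H](O[Si](CC)(CC)CC)/C=C/C(=O)OC)[C@H](C(=O)O)C(=C)CO[Si](C)(C)C(C)(C)C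
F5 | step 12 | methyl (2E,4S,6S,7R,8RS)-7-[3-(tert-butyldimethylsilyloxy)prop-1-en-2-yl]-8-chloro-6-ethenyl-6-methyl-8-(phenoxycarbonyloxy)-4-(triethylsilyloxy)oct-2-enoate | C=C[C@](C)(C[C@H](O[Si](CC)(CC)CC)/C=C/C(=O)OC)[C@@H](C(Cl)OC(=O)Oc1ccccc1)C(=C)CO[Si](C)(C)C(C)(C)C
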